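**Design of a total synthesis of CNP0220090.1 (compound 16) by asymmetric protonation and para-quinone methide cyclisation**

## The problem

Compound 16 is an 8–5′ neolignan monosulfate: a trans-2-aryl-3-(hydroxymethyl)-2,3-dihydrobenzofuran. Ring B (O1, C2, C3, C3a, C7a) is fused to aromatic ring A (C3a to C7a, methoxy at C7, 3-sulfooxypropyl chain at C5) and carries ring C (4-hydroxy-3-methoxyphenyl) on C2 and the hydroxymethyl carbon C9 on C3. The skeleton is two C6–C3 units joined by C3–C3a and O1–C2, so the difficulty is the two adjacent stereocentres, C2 (S) and C3 (R), which must be trans and of one absolute sense. They are unequal partners. C2 is a benzylic ether carbon para to the free phenol of ring C and can open to a para-quinone methide and close again, so it settles trans to whatever stands at C3. C3 is a plain C–H centre that cannot be corrected later, so it must be set absolutely and then controls C2. The same lability forbids strong acid or hot base once ring B exists with the ring C phenol free. Three hydroxyls (phenol, hindered primary C9–OH, unhindered primary chain OH) must be told apart so that only the chain oxygen is sulfated, and the polar, acid-sensitive sulfate monoester must come last. The enabling feature is that C2 is benzylic to ring C and para to its hydroxyl: the open-chain C2=C3 stilbene is a tautomer of a para-quinone methide electrophilic at C2, and O1 on ring A sits five atoms away (O1–C7a–C3a–C3–C2), so one proton delivered to C3 can close ring B and create both stereocentres.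

## Retrosynthesis

**End game, 16 back to 12.** The S–O bond of the sulfate and the two acetyl C–O bonds are cut. Compound 16 comes from the diacetate sulfate 15, this from alcohol 14 by O-sulfation, 14 from silyl ether 13, and 13 from phenol 12 by acetylation. Sulfating last avoids carrying an ionic group through the route. Acetates on the phenol and on C9 leave the chain hydroxyl as the only nucleophile and fall off together under mild base that does not harm a sulfate monoester anion. The chain oxygen carries a tert-butyldiphenylsilyl ether rather than a smaller silyl group, because it must survive the strong acid of the ring closure and still leave with buffered fluoride beside two acetates.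

**Ring B, 12 back to 11.** The O1–C2 bond and the C3–H bond are cut, which opens ring B to the (E)-stilbene 11. The neighbouring cuts (C3–C3a by arylation, O1–C7a by aryl ether formation, C2–C3 by an aldol-type union) each need an extra stereocontrolling device or a prefunctionalised ring A. This cut uses what the molecule already offers: the para-hydroxyl of ring C makes C2 a latent cation. Compound 11 has no stereocentre and no ring B. The forward step must deliver a proton to one face of C3 and close the ring trans. C9 is kept as CH2OAc and not as an ester carbonyl, so that the alkene stays electron-rich and C3, once protonated, cannot epimerise.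

**Phenols and C9, 11 back to 8.** Compound 11 comes from triacetate 10 by removal of the two aryl acetates, 10 from triol 9, and 9 from the 3-arylidene lactone 8 by hydride reduction. In 8 a single lactone protects O1 and holds C9 at the acid level, so one reduction releases both the nucleophile and the hydroxymethyl group. A direct selective acetylation of 9 is possible but less certain, so the detour through 10 is accepted.

**The alkene, 8 back to 6 and 7.** The C2=C3 double bond is cut by a Knoevenagel disconnection into the benzofuran-2(3H)-one 6 and vanillin 7. Cross-coupling routes to the same trisubstituted alkene would need a halogenated ring A and a stereodefined alkenyl metal. Here the lactone CH2 is acidic enough to condense with an unprotected hydroxy aldehyde, and ring C arrives complete.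

**The acetic acid unit, 6 back to 2 and 3.** The C3–C3a bond is cut. Lactone 6 comes from the 3-hydroxy lactone 5 by deoxygenation, and 5 from phenol 2 and glyoxylic acid 3 through the ortho-hydroxymandelic acid 4. The phenol has a blocked para position and one free ortho position, so the regiochemistry is fixed by the substrate. An allylation, Claisen rearrangement and oxidative cleavage sequence would be longer and would expose a guaiacol to periodate. The price is one reduction to take the carbinol out again.

**Protection, 2 back to 1.** Phenol 2 is the silyl ether of commercial dihydroconiferyl alcohol 1, which already holds ring A, its methoxy group and the three-carbon chain with its oxygen.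

## Roads not taken

**Alternative 1:** Ring A is cut at C3a–C4 and C7–C7a and built on a lactone that already holds C2 and C3. In the forward step the silyl ketene acetal A1 (dienophile C3a=C7a) is heated with the bromopyrone ester A2. Cycloaddition, decarboxylation and loss of the silyloxy group give the aromatic ester A3.
- Merits: both stereocentres sit in a simple trans γ-butyrolactone that established enolate chemistry can deliver, so stereocontrol rests on known ground. In this respect the road is better than the chosen plan. The polarised pyrone also fixes the regiochemistry.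
- Weak points: A3 has bromine where the C7 methoxy belongs and an ester where the hydroxypropyl chain belongs. A C–O coupling, a two-carbon homologation and several redox steps must follow, all on a compound with a labile benzylic ether. In the aromatisation the ketal carbon C7a can lose the ring oxygen O1 instead of the silyloxy group, which would open ring B. Two benzyl ethers must finally be removed by hydrogenolysis beside the benzylic C2–O1 bond.
- Comparison: the chosen plan starts from arenes that already carry every ring substituent and needs about half as many steps after ring formation. Against the better-secured stereochemistry of A3 it sets this brevity and a fallback built on known chemistry.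

**Alternative 2:** Three bonds of ring A (C3a–C7a, C4–C5, C6–C7) are cut, so rings A and B form together. In the forward step diyne A4 (alkynyl ether on O1, ethynyl on C3) and alkyne A5 are cyclotrimerised with [Rh(cod)2]BF4 and racemic BINAP (monovalent rhodium) to give A6.
- Merits: this is the most convergent ring construction of the four and fully atom-economical, and the side chain arrives with its oxygen in place. In bond-forming economy of the key step it is better than the chosen plan.
- Weak points: C7 emerges as a triethylsilyl arene, which has no direct route to an aryl methyl ether; ipso-halogenation and a C–O coupling must follow. The untethered alkyne A5 can insert in two orientations, so the chain may end at C6 instead of C5. The alkynyl ether of a secondary benzylic alcohol with a β-hydrogen is thermally fragile. The two stereocentres of A4 need their own asymmetric synthesis, so enantiocontrol is moved upstream rather than solved.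
- Comparison: the chosen plan sets against the elegance of A6 robust, commercially based precursors, certain regiochemistry on ring A and a shorter end game.

**Alternative 3:** The C2–aryl bond to ring C and the C3–C3a bond are cut. In the forward step the aryllithium A9 forms the boron ate complex of alkenylboronate A7. With Pd(OAc)2 and a Mandyphos ligand (zerovalent palladium formed in situ) the ring A triflate A8 triggers a 1,2-shift of ring C to C2 and couples at C3, giving boronic ester A10. Oxidation of C–B and closure of O1–C2 would follow.
- Merits: both stereocentres are set in one catalytic enantioselective step of an established reaction class. In precedent for enantiocontrol this road is better than the chosen plan.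
- Weak points: A8 is an electron-rich triflate with an ortho substituent, a poor partner for oxidative addition. A7 is a β-substituted alkenylboronate whose alkylpalladium intermediate has a β-benzyloxy group that can be eliminated. Ring A must carry an extra oxygen at C3a for the triflate, which dihydroconiferyl alcohol lacks, so additional oxygenation and differentiation of two neighbouring phenols is needed. After A10 there remain oxidation, deprotection, ring closure and hydrogenolysis of two benzyl ethers.
- Comparison: the chosen plan sets against the proven enantioselectivity three commercial building blocks with all substituents in place, thermodynamic control of the trans ring, no hydrogenolysis, and a fallback on known chemistry for its one untested step.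

Key step: step 8

Remark on the chemistry (assumption): the hydrogen sulfate drawn for the target is taken as the sulfate monoester; 15 and 16 are written as free acids but handled as sodium salts, and the free acid of 16 is liberated only at the end by cation exchange in cold dilute solution. TBDPS stands for tert-butyldiphenylsilyl.

## Route

Step 1
Reactants: 1 dihydroconiferyl alcohol, 4-(3-hydroxypropyl)-2-methoxyphenol
Product: 2 4-[3-(TBDPS-oxy)propyl]-2-methoxyphenol
Conditions: TBDPSCl (1.05 equiv), imidazole (2.2 equiv), CH2Cl2, 0 °C to rt
Reagents that add atoms: tert-butyldiphenylsilyl chloride, CC(C)(C)[Si](Cl)(c1ccccc1)c1ccccc1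
Why: Silylation of an alcohol; the unhindered primary alkanol reacts with the bulky silyl chloride much faster than the hindered, hydrogen-bonded guaiacyl phenol, and any aryl silyl ether formed is cleaved by a short K2CO3/MeOH wash. The diphenyl-tert-butylsilyl group is chosen because it must survive the strong acid of step 8.

Step 2
Reactants: 2 4-[3-(TBDPS-oxy)propyl]-2-methoxyphenol; 3 glyoxylic acid (used as the monohydrate)
Product: 5 racemic 3-hydroxy-7-methoxy-5-[3-(TBDPS-oxy)propyl]benzofuran-2(3H)-one, via ortho-hydroxymandelic acid 4 (not isolated)
Conditions: NaOH (3 equiv), H2O–1,4-dioxane, 40 °C; 1 M HCl to pH 3, 0 °C; then p-TsOH·H2O (2 mol%), toluene, 70 °C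
Reagents that add atoms: none
Why: Phenolate ortho-hydroxyalkylation by glyoxylate (an aldol-type aromatic substitution): the para position is blocked by the chain and C6 is the only free position ortho to the phenoxide oxygen, so the mandelic acid forms at the future C3a, and mild acid then closes the five-membered aryl lactone. The silyl ether tolerates dilute base at 40 °C and a catalytic sulfonic acid in toluene.

Step 3
Reactants: 5 racemic 3-hydroxy-7-methoxy-5-[3-(TBDPS-oxy)propyl]benzofuran-2(3H)-one
Product: 6 7-methoxy-5-[3-(TBDPS-oxy)propyl]benzofuran-2(3H)-one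
Conditions: SmI2 (2.5 equiv, divalent samarium), t-BuCO2H (2.5 equiv), THF–HMPA, rt
Reagents that add atoms: none
Why: Samarium diiodide α-deoxygenation of an α-hydroxy ester: electron transfer to the activated aryl lactone carbonyl, loss of the benzylic hydroxide and protonation of the samarium enolate by pivalic acid. The silyl ether and the arene are inert, and the racemic carbinol centre disappears.

Step 4
Reactants: 6 7-methoxy-5-[3-(TBDPS-oxy)propyl]benzofuran-2(3H)-one; 7 vanillin
Product: 8 (E)-3-(4-hydroxy-3-methoxybenzylidene)-7-methoxy-5-[3-(TBDPS-oxy)propyl]benzofuran-2(3H)-one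
Conditions: 7 (1.1 equiv), piperidine (0.2 equiv), AcOH (0.2 equiv), toluene, 4 Å molecular sieves, 80 °C
Reagents that add atoms: none
Why: Knoevenagel condensation; the lactone CH2 is unusually acidic because its enolate is an aromatic 2-benzofuranolate, so catalytic piperidinium acetate suffices and the phenol of vanillin needs no protection. The E isomer (ring C anti to the lactone carbonyl) is the more stable one, and the alkene geometry is not a stereo-element of the target because step 8 passes through a cation.

Step 5
Reactants: 8 (E)-3-(4-hydroxy-3-methoxybenzylidene)-7-methoxy-5-[3-(TBDPS-oxy)propyl]benzofuran-2(3H)-one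
Product: 9 (E)-2-{2-hydroxy-3-methoxy-5-[3-(TBDPS-oxy)propyl]phenyl}-3-(4-hydroxy-3-methoxyphenyl)prop-2-en-1-ol
Conditions: i-Bu2AlH (5 equiv), CH2Cl2–toluene, −78 to 0 °C; aqueous potassium sodium tartrate (KNaC4H4O6)
Reagents that add atoms: none
Why: 1,2-Reduction of an α,β-unsaturated aryl lactone by i-Bu2AlH through the lactol to the allylic alcohol, which releases the ring A phenol (the future O1) and leaves C9 at the alcohol level. One equivalent is consumed by the ring C phenol; the alkene geometry and the silyl ether are untouched.

Step 6
Reactants: 9 (E)-2-{2-hydroxy-3-methoxy-5-[3-(TBDPS-oxy)propyl]phenyl}-3-(4-hydroxy-3-methoxyphenyl)prop-2-en-1-ol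
Product: 10 (E)-2-{2-acetoxy-3-methoxy-5-[3-(TBDPS-oxy)propyl]phenyl}-3-(4-acetoxy-3-methoxyphenyl)allyl acetate
Conditions: Ac2O (5 equiv), pyridine, DMAP (cat.), CH2Cl2, 0 °C to rt
Reagents that add atoms: acetic anhydride, CC(=O)OC(C)=O
Why: Exhaustive acetylation with nucleophilic catalysis; it caps C9–OH as the acetate wanted in step 8 and converts the acid-sensitive para-hydroxycinnamyl alcohol into a stable, easily purified triacetate.

Step 7
Reactants: 10 (E)-2-{2-acetoxy-3-methoxy-5-[3-(TBDPS-oxy)propyl]phenyl}-3-(4-acetoxy-3-methoxyphenyl)allyl acetate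
Product: 11 (E)-2-{2-hydroxy-3-methoxy-5-[3-(TBDPS-oxy)propyl]phenyl}-3-(4-hydroxy-3-methoxyphenyl)allyl acetate
Conditions: N2H4·AcOH (2.4 equiv), DMF, rt
Reagents that add atoms: none
Why: Chemoselective hydrazinolysis of aryl acetates; phenoxide is by far the better leaving group, so both phenolic acetates are removed while the allylic alkyl acetate stays. The buffered, nearly neutral reagent is the one suited to para-acetoxycinnamyl acetates because it does not build up the phenoxide that could expel the allylic acetate.

Step 8
Reactants: 11 (E)-2-{2-hydroxy-3-methoxy-5-[3-(TBDPS-oxy)propyl]phenyl}-3-(4-hydroxy-3-methoxyphenyl)allyl acetate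
Product: 12 {(2S,3R)-2-(4-hydroxy-3-methoxyphenyl)-7-methoxy-5-[3-(TBDPS-oxy)propyl]-2,3-dihydrobenzofuran-3-yl}methyl acetate
Conditions: confined chiral imidodiphosphorimidate Brønsted acid (BINOL-derived, 3,3′-diaryl, N-SO2CF3; 5 mol%), dry CHCl3, −20 to 0 °C, stopped at full conversion
Reagents that add atoms: none
Why: Proposed new method: the confined chiral acid should transfer its proton to C3, the terminus of the para-hydroxystyrene system of ring C, so that C2 becomes the carbon of a protonated para-quinone methide held as a contact ion pair with the chiral anion; the ring A hydroxyl, five atoms away, then adds to C2 and the resulting oxonium ion returns the proton to the catalyst. The closest known reaction types are the asymmetric intramolecular hydroalkoxylation of alkenes with confined chiral Brønsted acids, chiral phosphoric acid additions to para-quinone methides generated in situ, and the acid-mediated cyclisation of 2-hydroxystilbenes to 2-aryl-2,3-dihydrobenzofurans; what is new is that the proton transfer itself creates the stereocentre. Ring B closes by O1–C2 bond formation, formally 5-endo-trig with respect to the stilbene C2=C3 bond but in fact the capture of a benzylic cation, which is 5-exo-trig with respect to the quinone methide C2=C(aryl) bond and therefore unstrained. C3 is set under catalyst control by the face on which the proton is delivered inside the chiral pocket; which antipode of the catalyst leads to 3R has to be found by trial, both being accessible from (R)- and (S)-BINOL. C2 is set under substrate control: the cation rotates freely, O1 adds anti to the acetoxymethyl group, and any cis isomer can reopen under the acid and close again to the more stable trans ring without touching C3, which means 2S once C3 is R. The step needs protonation at C3 in preference to C2, which the para-hydroxyl of ring C secures by stabilising the C2 cation while the fast ring closure drains it, and it needs the allylic C9–O bond to stay intact, for which C9 is carried as an acetate (a poor leaving group under a Brønsted acid in an aprotic medium) and not as the free alcohol. The TBDPS ether is chosen to withstand the acid, and low temperature with a stop at full conversion limits reversal of the protonation, the one path by which the configuration at C3 could be lost.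

Step 9
Reactants: 12 {(2S,3R)-2-(4-hydroxy-3-methoxyphenyl)-7-methoxy-5-[3-(TBDPS-oxy)propyl]-2,3-dihydrobenzofuran-3-yl}methyl acetate
Product: 13 {(2S,3R)-2-(4-acetoxy-3-methoxyphenyl)-7-methoxy-5-[3-(TBDPS-oxy)propyl]-2,3-dihydrobenzofuran-3-yl}methyl acetate
Conditions: Ac2O (2 equiv), pyridine, CH2Cl2, 0 °C to rt
Reagents that add atoms: acetic anhydride, CC(=O)OC(C)=O
Why: Acetylation of the phenol, so that after desilylation the chain hydroxyl is the only site open to sulfation. The aryl acetate also lowers the tendency of C2 to ionise in the next steps; both stereocentres are untouched.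

Step 10
Reactants: 13 {(2S,3R)-2-(4-acetoxy-3-methoxyphenyl)-7-methoxy-5-[3-(TBDPS-oxy)propyl]-2,3-dihydrobenzofuran-3-yl}methyl acetate
Product: 14 [(2S,3R)-2-(4-acetoxy-3-methoxyphenyl)-5-(3-hydroxypropyl)-7-methoxy-2,3-dihydrobenzofuran-3-yl]methyl acetate
Conditions: HF·pyridine, pyridine, THF, 0 °C to rt
Reagents that add atoms: none
Why: Fluoride-driven cleavage of the Si–O bond; buffered HF·pyridine removes the primary silyl ether without the basicity of Bu4NF, which would cleave the aryl acetate, and both acetates and the benzylic ether are stable to it.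

Step 11
Reactants: 14 [(2S,3R)-2-(4-acetoxy-3-methoxyphenyl)-5-(3-hydroxypropyl)-7-methoxy-2,3-dihydrobenzofuran-3-yl]methyl acetate
Product: 15 3-[(2S,3R)-3-(acetoxymethyl)-2-(4-acetoxy-3-methoxyphenyl)-7-methoxy-2,3-dihydrobenzofuran-5-yl]propyl hydrogen sulfate (kept as the sodium salt)
Conditions: SO3·pyridine (3 equiv), pyridine, rt; aqueous NaHCO3
Reagents that add atoms: sulfur trioxide–pyridine complex, [O-]S(=O)(=O)[n+]1ccccc1
Why: O-Sulfation of a primary alcohol with the SO3·pyridine complex; the phenol and C9–OH are masked as acetates, so only the chain oxygen can react, and the basic medium protects the benzylic ether.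

Step 12
Reactants: 15 3-[(2S,3R)-3-(acetoxymethyl)-2-(4-acetoxy-3-methoxyphenyl)-7-methoxy-2,3-dihydrobenzofuran-5-yl]propyl hydrogen sulfate
Product: 16 3-[(2S,3R)-2-(4-hydroxy-3-methoxyphenyl)-3-(hydroxymethyl)-7-methoxy-2,3-dihydrobenzofuran-5-yl]propyl hydrogen sulfate (CNP0220090.1)
Conditions: K2CO3 (0.3 equiv), MeOH, 0 °C to rt; then Dowex 50W-X8 (H+ form), MeOH–H2O, 0 °C
Reagents that add atoms: none
Why: Zemplén-type base-catalysed transesterification removes the aryl and the alkyl acetate as methyl acetate; a sulfate monoester anion is inert to methoxide and C3 bears no acidifying group, so neither stereocentre is at risk. Brief cation exchange in the cold then gives the hydrogen sulfate.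

## Compound list

1 | dihydroconiferyl alcohol, 4-(3-hydroxypropyl)-2-methoxyphenol | COc1cc(CCCO)ccc1O | starting material
2 | 4-[3-(TBDPS-oxy)propyl]-2-methoxyphenol | COc1cc(CCCO[Si](c2ccccc2)(c2ccccc2)C(C)(C)C)ccc1O | intermediate
3 | glyoxylic acid | O=CC(=O)O | starting material
4 | racemic 2-hydroxy-2-{2-hydroxy-3-methoxy-5-[3-(TBDPS-oxy)propyl]phenyl}acetic acid (ortho-hydroxymandelic acid) | COc1cc(CCCO[Si](c2ccccc2)(c2ccccc2)C(C)(C)C)cc(C(O)C(=O)O)c1O | intermediate
5 | racemic 3-hydroxy-7-methoxy-5-[3-(TBDPS-oxy)propyl]benzofuran-2(3H)-one | COc1cc(CCCO[Si](c2ccccc2)(c2ccccc2)C(C)(C)C)cc2c1OC(=O)C2O | intermediate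
6 | 7-methoxy-5-[3-(TBDPS-oxy)propyl]benzofuran-2(3H)-one | COc1cc(CCCO[Si](c2ccccc2)(c2ccccc2)C(C)(C)C)cc2c1OC(=O)C2 | intermediate
7 | vanillin, 4-hydroxy-3-methoxybenzaldehyde | COc1cc(C=O)ccc1O | starting material
8 | (E)-3-(4-hydroxy-3-methoxybenzylidene)-7-methoxy-5-[3-(TBDPS-oxy)propyl]benzofuran-2(3H)-one | COc1cc(/C=C2/C(=O)Oc3c(OC)cc(CCCO[Si](c4ccccc4)(c4ccccc4)C(C)(C)C)cc32)ccc1O | intermediate
9 | (E)-2-{2-hydroxy-3-methoxy-5-[3-(TBDPS-oxy)propyl]phenyl}-3-(4-hydroxy-3-methoxyphenyl)prop-2-en-1-ol | COc1cc(/C=C(/CO)c2cc(CCCO[Si](c3ccccc3)(c3ccccc3)C(C)(C)C)cc(OC)c2O)ccc1O | intermediate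
10 | (E)-2-{2-acetoxy-3-methoxy-5-[3-(TBDPS-oxy)propyl]phenyl}-3-(4-acetoxy-3-methoxyphenyl)allyl acetate | COc1cc(/C=C(/COC(C)=O)c2cc(CCCO[Si](c3ccccc3)(c3ccccc3)C(C)(C)C)cc(OC)c2OC(C)=O)ccc1OC(C)=O | intermediate
11 | (E)-2-{2-hydroxy-3-methoxy-5-[3-(TBDPS-oxy)propyl]phenyl}-3-(4-hydroxy-3-methoxyphenyl)allyl acetate | COc1cc(/C=C(/COC(C)=O)c2cc(CCCO[Si](c3ccccc3)(c3ccccc3)C(C)(C)C)cc(OC)c2O)ccc1O | intermediate
12 | {(2S,3R)-2-(4-hydroxy-3-methoxyphenyl)-7-methoxy-5-[3-(TBDPS-oxy)propyl]-2,3-dihydrobenzofuran-3-yl}methyl acetate (trans) | COc1cc([C@H]2Oc3c(OC)cc(CCCO[Si](c4ccccc4)(c4ccccc4)C(C)(C)C)cc3[C@@H]2COC(C)=O)ccc1O | intermediate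
13 | {(2S,3R)-2-(4-acetoxy-3-methoxyphenyl)-7-methoxy-5-[3-(TBDPS-oxy)propyl]-2,3-dihydrobenzofuran-3-yl}methyl acetate | COc1cc([C@H]2Oc3c(OC)cc(CCCO[Si](c4ccccc4)(c4ccccc4)C(C)(C)C)cc3[C@@H]2COC(C)=O)ccc1OC(C)=O | intermediate
14 | [(2S,3R)-2-(4-acetoxy-3-methoxyphenyl)-5-(3-hydroxypropyl)-7-methoxy-2,3-dihydrobenzofuran-3-yl]methyl acetate | COc1cc([C@H]2Oc3c(OC)cc(CCCO)cc3[C@@H]2COC(C)=O)ccc1OC(C)=O | intermediate
15 | 3-[(2S,3R)-3-(acetoxymethyl)-2-(4-acetoxy-3-methoxyphenyl)-7-methoxy-2,3-dihydrobenzofuran-5-yl]propyl hydrogen sulfate | COc1cc([C@H]2Oc3c(OC)cc(CCCOS(=O)(=O)O)cc3[C@@H]2COC(C)=O)ccc1OC(C)=O | intermediate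
16 | 3-[(2S,3R)-2-(4-hydroxy-3-methoxyphenyl)-3-(hydroxymethyl)-7-methoxy-2,3-dihydrobenzofuran-5-yl]propyl hydrogen sulfate (CNP0220090.1) | COc1cc([C@H]2Oc3c(OC)cc(CCCOS(=O)(=O)O)cc3[C@@H]2CO)ccc1O | target

## Step count and risk

Total step count: 12. Longest linear sequence: 12 steps, from 1 to 16; 3 and 7 enter in steps 2 and 4.

Least certain steps:

**Step 8 (key step, proposed new method).**
- What may go wrong: the most likely failure is poor facial selectivity in the proton transfer. The alkene carbon is flat and fully substituted, two phenols can hydrogen-bond to the chiral anion in competing ways, and reversible protonation can wash out whatever selectivity is reached. Ionisation of the allylic acetate is the second concern.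
- Fallback: the trans-dihydrobenzofuran is made by an enantioselective intramolecular C–H insertion of a rhodium carbenoid, a reaction established for cis-2-aryl-2,3-dihydrobenzofuran-3-carboxylates. It sets out from 6 and returns to the route at 13.
- Methanolysis (K2CO3, MeOH) opens the lactone of 6 to methyl 2-{2-hydroxy-3-methoxy-5-[3-(TBDPS-oxy)propyl]phenyl}acetate F1.
- O-Alkylation with commercial 4-benzyloxy-3-methoxybenzyl chloride (K2CO3, NaI, DMF) gives the benzyl aryl ether F2.
- Regitz diazo transfer (4-acetamidobenzenesulfonyl azide, DBU, MeCN) gives the aryldiazoacetate F3.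
- Rh2(R-PTTL)4 or its antipode (PTTL = N-phthaloyl-tert-leucinate, divalent rhodium; toluene, −60 °C) inserts the carbenoid into the benzylic C–H bond and gives the cis ester F4 with C2 set as S.
- NaOMe in MeOH epimerises C3 to the trans ester F5, and LiAlH4 in THF reduces it to the primary alcohol F6.
- Hydrogenolysis (H2, Pd/C, EtOAc) frees the ring C phenol to give the diol F7, and Ac2O/pyridine acetylates both hydroxyls to give 13.

**Step 2.**
- What may go wrong: slow attack at the single free ortho position of a lipophilic phenoxide, so that disproportionation of glyoxylate and a second arylation of the carbinol during the acidic lactonisation take over.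
- Fallback: the acetic acid unit is introduced at the right oxidation level by cross-coupling, which also removes the need for step 3. It sets out from 2 and returns at 6.
- NBS (MeCN, 0 °C) brominates ortho to the hydroxyl and gives 2-bromo-6-methoxy-4-[3-(TBDPS-oxy)propyl]phenol F8.
- Coupling with the Reformatsky reagent BrZnCH2CO2t-Bu (Pd(dba)2, zerovalent palladium, Q-Phos, THF; one extra equivalent for the phenol) gives the tert-butyl arylacetate F9.
- p-TsOH in warm toluene cleaves the ester and closes the lactone to 6.

**Step 3.**
- What may go wrong: over-reduction or ring opening of the aryl lactone by the strongly reducing samarium/HMPA system, or sluggish loss of the poor hydroxide leaving group.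
- Fallback: from 5, the carbinol is acetylated (Ac2O, pyridine) to the 3-acetoxy lactone F10. Its doubly activated benzylic acetate is removed by catalytic hydrogenolysis (H2, Pd/C, EtOAc), which returns to the route at 6.

**Step 4.**
- What may go wrong: aminolysis of the reactive aryl lactone by piperidine and low electrophilicity of vanillin as its phenoxide, leading to incomplete condensation and E/Z mixtures.
- Fallback: a Perkin-type condensation without an amine. Compounds 6 and 7 in Ac2O/Et3N at 80 °C give the (E)-3-(4-acetoxy-3-methoxybenzylidene) lactone F11, the aldehyde reacting as its more electrophilic acetate. The i-Bu2AlH of step 5, with one more equivalent, cleaves the aryl acetate reductively while it reduces the lactone, so the sequence rejoins the route at 9.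

**Step 7.**
- What may go wrong: once the ring C phenol is free, its phenoxide can expel the allylic acetate through a vinylogous quinone methide. An acetyl group can also migrate, and the hindered ring A acetate may react slowly.
- Fallback: the triacetate is avoided. Only the aliphatic hydroxyl of 9 is acetylated with immobilised Candida antarctica lipase B and vinyl acetate in t-BuOMe at 40 °C, a catalyst that does not acylate phenols. This goes from 9 directly to 11 and makes no new compound.

## Further compounds

F1 | step 8 | methyl 2-{2-hydroxy-3-methoxy-5-[3-(TBDPS-oxy)propyl]phenyl}acetate | COC(=O)Cc1cc(CCCO[Si](c2ccccc2)(c2ccccc2)C(C)(C)C)cc(OC)c1O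
F2 | step 8 | methyl 2-{2-[(4-benzyloxy-3-methoxyphenyl)methoxy]-3-methoxy-5-[3-(TBDPS-oxy)propyl]phenyl}acetate | COC(=O)Cc1cc(CCCO[Si](c2ccccc2)(c2ccccc2)C(C)(C)C)cc(OC)c1OCc1ccc(OCc2ccccc2)c(OC)c1
F3 | step 8 | methyl 2-diazo-2-{2-[(4-benzyloxy-3-methoxyphenyl)methoxy]-3-methoxy-5-[3-(TBDPS-oxy)propyl]phenyl}acetate | COC(=O)C(=[N+]=[N-])c1cc(CCCO[Si](c2ccccc2)(c2ccccc2)C(C)(C)C)cc(OC)c1OCc1ccc(OCc2ccccc2)c(OC)c1
F4 | step 8 | methyl (2S,3R)-2-(4-benzyloxy-3-methoxyphenyl)-7-methoxy-5-[3-(TBDPS-oxy)propyl]-2,3-dihydrobenzofuran-3-carboxylate (cis) | COc1cc([C@H]2Oc3c(OC)cc(CCCO[Si](c4ccccc4)(c4ccccc4)C(C)(C)C)cc3[C@H]2C(=O)OC)ccc1OCc1ccccc1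
F5 | step 8 | methyl (2S,3S)-2-(4-benzyloxy-3-methoxyphenyl)-7-methoxy-5-[3-(TBDPS-oxy)propyl]-2,3-dihydrobenzofuran-3-carboxylate (trans) | COc1cc([C@H]2Oc3c(OC)cc(CCCO[Si](c4ccccc4)(c4ccccc4)C(C)(C)C)cc3[C@@H]2C(=O)OC)ccc1OCc1ccccc1
F6 | step 8 | {(2S,3R)-2-(4-benzyloxy-3-methoxyphenyl)-7-methoxy-5-[3-(TBDPS-oxy)propyl]-2,3-dihydrobenzofuran-3-yl}methanol | COc1cc([C@H]2Oc3c(OC)cc(CCCO[Si](c4ccccc4)(c4ccccc4)C(C)(C)C)cc3[C@@H]2CO)ccc1OCc1ccccc1
F7 | step 8 | 4-{(2S,3R)-3-(hydroxymethyl)-7-methoxy-5-[3-(TBDPS-oxy)propyl]-2,3-dihydrobenzofuran-2-yl}-2-methoxyphenol | COc1cc([C@H]2Oc3c(OC)cc(CCCO[Si](c4ccccc4)(c4ccccc4)C(C)(C)C)cc3[C@@H]2CO)ccc1O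
F8 | step 2 | 2-bromo-6-methoxy-4-[3-(TBDPS-oxy)propyl]phenol | COc1cc(CCCO[Si](c2ccccc2)(c2ccccc2)C(C)(C)C)cc(Br)c1O
F9 | step 2 | tert-butyl 2-{2-hydroxy-3-methoxy-5-[3-(TBDPS-oxy)propyl]phenyl}acetate | CC(C)(C)OC(=O)Cc1cc(CCCO[Si](c2ccccc2)(c2ccccc2)C(C)(C)C)cc(OC)c1O
F10 | step 3 | racemic 3-acetoxy-7-methoxy-5-[3-(TBDPS-oxy)propyl]benzofuran-2(3H)-one | COc1cc(CCCO[Si](c2ccccc2)(c2ccccc2)C(C)(C)C)cc2c1OC(=O)C2OC(C)=O
F11 | step 4 | (E)-3-(4-acetoxy-3-methoxybenzylidene)-7-methoxy-5-[3-(TBDPS-oxy)propyl]benzofuran-2(3H)-one | COc1cc(/C=C2/C(=O)Oc3c(OC)cc(CCCO[Si](c4ccccc4)(c4ccccc4)C(C)(C)C)cc32)ccc1OC(C)=O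
F0 | step 7 | none | none
A1 | alternative 1 | tert-butyldimethylsilyl ketene acetal of trans-5-(4-benzyloxy-3-methoxyphenyl)-4-(benzyloxymethyl)dihydrofuran-2(3H)-one | COc1cc([C@H]2OC(O[Si](C)(C)C(C)(C)C)=C[C@@H]2COCc2ccccc2)ccc1OCc1ccccc1
A2 | alternative 1 | methyl 3-bromo-2-oxo-2H-pyran-5-carboxylate | COC(=O)C1=COC(=O)C(Br)=C1
A3 | alternative 1 | methyl trans-2-(4-benzyloxy-3-methoxyphenyl)-3-(benzyloxymethyl)-7-bromo-2,3-dihydrobenzofuran-5-carboxylate | COc1cc([C@H]2Oc3c(Br)cc(C(=O)OC)cc3[C@@H]2COCc2ccccc2)ccc1OCc1ccccc1
A4 | alternative 2 | 1-(4-benzyloxy-3-methoxyphenyl)-2-(benzyloxymethyl)but-3-ynyl (triethylsilyl)ethynyl ether | COc1cc([C@@H](OC#C[Si](CC)(CC)CC)[C@@H](COCc2ccccc2)C#C)ccc1OCc1ccccc1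
A5 | alternative 2 | tert-butyldimethyl(pent-4-yn-1-yloxy)silane | C#CCCCO[Si](C)(C)C(C)(C)C
A6 | alternative 2 | trans-2-(4-benzyloxy-3-methoxyphenyl)-3-(benzyloxymethyl)-5-[3-(tert-butyldimethylsilyloxy)propyl]-7-triethylsilyl-2,3-dihydrobenzofuran | COc1cc([C@H]2Oc3c([Si](CC)(CC)CC)cc(CCCO[Si](C)(C)C(C)(C)C)cc3[C@@H]2COCc2ccccc2)ccc1OCc1ccccc1
A7 | alternative 3 | (E)-2-(3-benzyloxyprop-1-enyl)-4,4,5,5-tetramethyl-1,3,2-dioxaborolane | CC1(C)OB(/C=C/COCc2ccccc2)OC1(C)C
A8 | alternative 3 | 3-methoxy-2-(methoxymethoxy)-5-[3-(tert-butyldimethylsilyloxy)propyl]phenyl trifluoromethanesulfonate | COCOc1c(OC)cc(CCCO[Si](C)(C)C(C)(C)C)cc1OS(=O)(=O)C(F)(F)F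
A9 | alternative 3 | 4-benzyloxy-3-methoxyphenyllithium | [Li]c1ccc(OCc2ccccc2)c(OC)c1
A10 | alternative 3 | anti-1-(4-benzyloxy-3-methoxyphenyl)-2-{3-methoxy-2-(methoxymethoxy)-5-[3-(tert-butyldimethylsilyloxy)propyl]phenyl}-3-benzyloxypropylboronic acid pinacol ester | COc1cc([C@@H](B2OC(C)(C)C(C)(C)O2)[C@@H](COCc2ccccc2)c2cc(CCCO[Si](C)(C)C(C)(C)C)cc(OC)c2OCOC)ccc1OCc1ccccc1
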